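**Plan**

- Retrosynthesis removes the C13 acetate and the C15=C17 methylene, then opens the 14-membered ring at C8–C9. The E-C7=C8(Me) alkene and the C11–C12 oxirane of that ring are bridged only by C9H2–C10H2, so a C8 alkenyl iodide and a C9=C10 vinyl epoxide can be joined sp2–sp3 with the alkene geometry already fixed.
- Further cuts: C9=C10 (Wittig), the oxirane C–O bonds (Sharpless), the lactone C16 oxidation level (from a C15=C16 vinyl group), C1–C2 (allylboration), C1=C15 (cross-metathesis), C13–C14 (allylation); in the C2–C8 arm, C5–C6 and C4–CH3.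
- Forward: a C2–C8 iodo-dienal (from ethyl acetoacetate and 1-bromobut-2-yne) and a C10–C16 Z-allylboronate (from prenol) are joined at C1–C2. The γ-lactone closes first, the oxirane second, the 14-membered carbocycle third; methylenation and the acetate come last.
- Stereochemistry: C13 from Ipc2B–allyl addition; C1/C2 (syn, hence the cis-lactone) from the Z-boronate geometry under chiral phosphoric acid control; C11/C12 from Sharpless epoxidation with L-(+)-DET. The E-alkenes come from enol phosphate/cuprate substitution, syn-hydrozirconation and E-selective SeO2 oxidation.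

Key step: step 19

**Remarks**

- Numbering (used from compound 19 on): C1 ring-fusion CH, C2 lactone OCH, C3=C4(Me), C5, C6, C7=C8(Me), C9, C10, C11–C12(Me) oxirane, C13 (O), C14, C15/C16 lactone α-carbon/C=O, C17 exocyclic CH2. CIP labels at C1, C2, C11 and C12 change along the route only because substituent priorities change; the spatial arrangement is that of 35 throughout.
- Assumption: the Ipc2B–allyl reagent made from (−)-Ipc2BOMe is taken to attack the Si face of the α-branched enal 13, and (R)-TRIP to direct allyl transfer to the Re face of enal 9, as these reagents do with aryl and alkenyl aldehydes; the antipodal reagent would be used if a model study showed otherwise.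
- Enolates and alkoxides formed by simple deprotonation are treated as salts of the parent compound and are not numbered.

**Route**

Step 1
Reactants: 1 ethyl acetoacetate; 2 1-bromobut-2-yne
Product: 3 ethyl 3-oxooct-6-ynoate
Conditions: NaH, THF, 0 °C; n-BuLi, 0 °C; then 2, 0 °C → rt; aq NH4Cl
Reagents that add atoms: none
Why: γ-Alkylation of the acetoacetate dianion: the more basic terminal carbanion displaces the propargylic bromide by SN2 and forms C5–C6.

Step 2
Reactants: 3 ethyl 3-oxooct-6-ynoate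
Product: 4 ethyl (2Z)-3-[(diethoxyphosphoryl)oxy]oct-2-en-6-ynoate
Conditions: NaH, Et2O, 0 °C; ClP(O)(OEt)2, 0 °C → rt
Reagents that add atoms: diethyl chlorophosphate, CCOP(Cl)(=O)OCC
Why: O-Phosphorylation of the chelated sodium enolate of a β-keto ester should give the Z-enol phosphate, which fixes the later C3=C4 geometry.

Step 3
Reactants: 4 Z-enol phosphate
Product: 5 ethyl (2E)-3-methyloct-2-en-6-ynoate
Conditions: Me2CuLi (from MeLi and CuI), Et2O, −78 → −45 °C
Reagents that add atoms: lithium dimethylcuprate, [Li+].C[Cu-]C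
Why: Cuprate substitution of an enol phosphate (addition–elimination with retention) should place the C4 methyl cis to the ester carbon and so give the E-trisubstituted enoate.

Step 4
Reactants: 5 ethyl (2E)-3-methyloct-2-en-6-ynoate
Product: 6 (2E)-3-methyloct-2-en-6-yn-1-ol
Conditions: DIBAL-H (2.2 equiv), CH2Cl2, −78 → 0 °C; Rochelle salt
Reagents that add atoms: none
Why: DIBAL-H 1,2-reduction of a conjugated ester to the allylic alcohol leaves the internal alkyne and the alkene geometry untouched.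

Step 5
Reactants: 6 (2E)-3-methyloct-2-en-6-yn-1-ol
Product: 8 (2E,6E)-7-iodo-3-methylocta-2,6-dien-1-ol, via alkenylzirconocene chloride 7 (not isolated)
Conditions: Cp2Zr(H)Cl (3 equiv), THF, 50 °C; then I2, THF, 0 °C
Reagents that add atoms: iodine, II
Why: Schwartz hydrozirconation–iodination: syn H–Zr addition to the 2-alkyne equilibrates under excess reagent to zirconium on the methyl-bearing carbon, and iodinolysis with retention should give the E-iodoalkene (one equivalent of reagent is consumed by the hydroxyl).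

Step 6
Reactants: 8 (2E,6E)-7-iodo-3-methylocta-2,6-dien-1-ol
Product: 9 (2E,6E)-7-iodo-3-methylocta-2,6-dienal
Conditions: MnO2, CH2Cl2, rt
Reagents that add atoms: none
Why: MnO2 oxidises allylic alcohols selectively to enals without touching the alkenyl iodide or the E-geometry.

Step 7
Reactants: 10 3-methylbut-2-en-1-ol (prenol)
Product: 11 tert-butyldimethyl[(3-methylbut-2-en-1-yl)oxy]silane
Conditions: TBSCl, imidazole, DMF, rt
Reagents that add atoms: tert-butyldimethylsilyl chloride, CC(C)(C)[Si](C)(C)Cl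
Why: Standard silylation of a primary alcohol masks the future C10 oxygen.

Step 8
Reactants: 11 prenyl TBS ether
Product: 13 (2E)-4-[(tert-butyldimethylsilyl)oxy]-2-methylbut-2-enal, via E-allylic alcohol 12 (not isolated)
Conditions: SeO2 (0.5 equiv), t-BuOOH, salicylic acid (cat.), CH2Cl2, rt; then MnO2, CH2Cl2, rt
Reagents that add atoms: tert-butyl hydroperoxide, CC(C)(C)OO (terminal oxidant; the oxygen is transferred by catalytic selenium dioxide, O=[Se]=O)
Why: SeO2 allylic oxidation (ene reaction then [2,3]-shift) attacks the methyl group trans to the chain of a gem-dimethyl alkene, and MnO2 converges the alcohol/aldehyde mixture to the E-enal.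

Step 9
Reactants: 13 (2E)-4-[(tert-butyldimethylsilyl)oxy]-2-methylbut-2-enal
Product: 15 (4S,5E)-7-[(tert-butyldimethylsilyl)oxy]-5-methylhepta-1,5-dien-4-ol, via diisopinocampheylborinate ester 14 (not isolated)
Conditions: (−)-Ipc2BOMe, allylMgBr, Et2O, −78 °C → rt; then 13, −78 °C; 3 M NaOH, 30% H2O2
Reagents that add atoms: allylmagnesium bromide, C=CC[Mg]Br (allyl group, delivered through Ipc2B–allyl)
Why: Brown allylation: the chair transition state of the Ipc2B–allyl reagent should deliver allyl to the Si face of the α-methyl enal and set C13 as S (reagent control).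

Step 10
Reactants: 15 (4S,5E)-7-[(tert-butyldimethylsilyl)oxy]-5-methylhepta-1,5-dien-4-ol
Product: 16 tert-butyl({(2E,4S)-4-[(4-methoxybenzyl)oxy]-3-methylhepta-2,6-dien-1-yl}oxy)dimethylsilane
Conditions: NaH, PMBCl, Bu4NI (cat.), THF/DMF, 0 °C → rt
Reagents that add atoms: 4-methoxybenzyl chloride, COc1ccc(CCl)cc1
Why: Williamson etherification gives a C13 ether that survives base, borane, palladium and enolate chemistry and can be removed oxidatively at the end without forming an alkoxide.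

Step 11
Reactants: 16 PMB ether; 17 2-allyl-4,4,5,5-tetramethyl-1,3,2-dioxaborolane
Product: 18 tert-butyl({(2E,4S,6Z)-4-[(4-methoxybenzyl)oxy]-3-methyl-8-(4,4,5,5-tetramethyl-1,3,2-dioxaborolan-2-yl)octa-2,6-dien-1-yl}oxy)dimethylsilane
Conditions: 17 (4 equiv), cyclometalated Ru–NHC nitrato (Z-selective) metathesis catalyst (5 mol %), THF, 35 °C, argon sparge
Reagents that add atoms: none
Why: Z-Selective cross-metathesis of a terminal alkene with allyl-Bpin should give the Z-γ-substituted allylboronate; the trisubstituted alkene is inert to the catalyst.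

Step 12
Reactants: 9 (2E,6E)-7-iodo-3-methylocta-2,6-dienal; 18 Z-allylboronate
Product: 20 (2E,4S,6S,7R,8E,12E)-1-[(tert-butyldimethylsilyl)oxy]-6-ethenyl-13-iodo-4-[(4-methoxybenzyl)oxy]-3,9-dimethyltetradeca-2,8,12-trien-7-ol (cembrane labels 1S,2R,13S), via pinacol borate ester 19 (not isolated)
Conditions: (R)-TRIP phosphoric acid (10 mol %), 4 Å MS, toluene, −30 → 0 °C; aq NaHCO3
Reagents that add atoms: none
Why: Chiral phosphoric acid catalysed allylboration through a closed chair transition state: the Z-geometry of 18 puts the C2 oxygen and C14 syn (C1), and the (R)-catalyst should direct attack to the Re face of the enal (C2).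

Step 13
Reactants: 20 syn-homoallylic alcohol
Product: 22 C2,C16-diol (the C15=C16 vinyl group of 20 converted to CH2CH2OH; 1R,2R,13S), via B-alkyl-9-BBN adduct 21 (not isolated)
Conditions: 9-BBN (2.5 equiv), THF, 0 °C → rt; then 3 M NaOH, 30% H2O2, 0 °C
Reagents that add atoms: hydrogen peroxide, OO
Why: Hydroboration–oxidation: 9-BBN adds anti-Markovnikov to the only monosubstituted alkene and ignores the three trisubstituted alkenes and the alkenyl iodide.

Step 14
Reactants: 22 C2,C16-diol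
Product: 24 (4S,5R)-4-{(2S,3E)-5-[(tert-butyldimethylsilyl)oxy]-2-[(4-methoxybenzyl)oxy]-3-methylpent-3-en-1-yl}-5-[(1E,5E)-6-iodo-2-methylhepta-1,5-dien-1-yl]dihydrofuran-2(3H)-one, via lactol 23 (not isolated)
Conditions: TEMPO (0.2 equiv), PhI(OAc)2 (2.5 equiv), CH2Cl2, rt
Reagents that add atoms: none
Why: TEMPO/PhI(OAc)2 oxidative lactonisation: the primary alcohol is oxidised first, the aldehyde closes onto the C2 hydroxyl, and the lactol is oxidised to the γ-lactone, cis-fused because of the syn diad.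

Step 15
Reactants: 24 cis-butanolide (10-OTBS, 13-OPMB)
Product: 25 (4S,5R)-4-{(2S,3E)-5-hydroxy-2-[(4-methoxybenzyl)oxy]-3-methylpent-3-en-1-yl}-5-[(1E,5E)-6-iodo-2-methylhepta-1,5-dien-1-yl]dihydrofuran-2(3H)-one
Conditions: HF·pyridine, pyridine, THF, 0 °C → rt
Reagents that add atoms: none
Why: Buffered fluoride cleaves the primary allylic silyl ether while lactone, PMB ether and alkenyl iodide are stable.

Step 16
Reactants: 25 C10 allylic alcohol
Product: 26 (4S,5R)-4-{(2S)-2-[(2S,3S)-3-(hydroxymethyl)-2-methyloxiran-2-yl]-2-[(4-methoxybenzyl)oxy]ethyl}-5-[(1E,5E)-6-iodo-2-methylhepta-1,5-dien-1-yl]dihydrofuran-2(3H)-one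
Conditions: Ti(OiPr)4 (10 mol %), L-(+)-DET (12 mol %), t-BuOOH, 4 Å MS, CH2Cl2, −20 °C
Reagents that add atoms: tert-butyl hydroperoxide, CC(C)(C)OO
Why: Sharpless asymmetric epoxidation of a geraniol-type E-allylic alcohol: L-(+)-DET should deliver oxygen to the face that gives the C11/C12 configuration of the target, and only the allylic alkene reacts.

Step 17
Reactants: 26 epoxy alcohol
Product: 27 (4S,5R)-4-{(2S)-2-[(2S,3R)-3-formyl-2-methyloxiran-2-yl]-2-[(4-methoxybenzyl)oxy]ethyl}-5-[(1E,5E)-6-iodo-2-methylhepta-1,5-dien-1-yl]dihydrofuran-2(3H)-one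
Conditions: Dess–Martin periodinane, NaHCO3, CH2Cl2, 0 °C → rt
Reagents that add atoms: none
Why: Buffered Dess–Martin oxidation converts 2,3-epoxy alcohols to epoxy aldehydes without epimerisation or oxirane opening.

Step 18
Reactants: 27 epoxy aldehyde
Product: 28 (4S,5R)-4-{(2S)-2-[(2S,3S)-3-ethenyl-2-methyloxiran-2-yl]-2-[(4-methoxybenzyl)oxy]ethyl}-5-[(1E,5E)-6-iodo-2-methylhepta-1,5-dien-1-yl]dihydrofuran-2(3H)-one
Conditions: Ph3PCH3Br, KHMDS, THF, 0 °C; then 27, −78 → 0 °C
Reagents that add atoms: methyltriphenylphosphonium bromide, C[P+](c1ccccc1)(c1ccccc1)c1ccccc1.[Br-]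
Why: Wittig methylenation of the aldehyde with a slight excess of ylide at low temperature forms C9=C10 much faster than the ylide can attack the lactone.

Step 19
Reactants: 28 vinyl epoxide / alkenyl iodide seco-lactone
Product: 30 (1S,2R,3E,7E,11S,12R,13S)-11,12-epoxy-13-[(4-methoxybenzyl)oxy]-17-norcembra-3,7-dien-16,2-olide (the target skeleton with C15 as CH2), via C9-alkylborane 29 (not isolated)
Conditions: 9-BBN (1.5 equiv), THF, 0 °C → rt; then syringe-pump addition to PdCl2(dppf) (15 mol %), AsPh3 (30 mol %), Cs2CO3 (3 equiv), DMF/THF/H2O, 50 °C, ca. 1 mM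
Reagents that add atoms: none
Why: 9-BBN adds only to the monosubstituted C9=C10 alkene with boron on C9, then Pd(0) inserts into the C8–I bond with retention, the base-activated borate transfers the primary C9 alkyl group and reductive elimination forms C8–C9. The closest known reaction type is the intramolecular B-alkyl Suzuki–Miyaura macrocyclisation of an alkenyl iodide bearing a remote terminal alkene. The 14-membered carbocycle closes from a 15-membered alkyl(alkenyl)palladacycle, and high dilution with slow addition favours ring closure over oligomerisation. No stereocentre is formed; the step needs retention of the E-C7=C8 geometry, which oxidative addition and reductive elimination both preserve, and it leaves the five existing stereocentres untouched. The vinyl epoxide is consumed by hydroboration before any Pd(0) is present, so π-allyl ionisation is excluded, and the oxirane oxygen sits on the carbon γ to boron, so β-alkoxide elimination is not open to the borane. Carbonate base in wet DMF spares the γ-lactone and the PMB ether.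

Step 20
Reactants: 30 17-nor macrolide
Product: 33 (1S,2S,3E,7E,11S,12R,13S)-11,12-epoxy-13-[(4-methoxybenzyl)oxy]cembra-3,7,15(17)-trien-16,2-olide, via Mannich base 31 (not isolated), via methiodide 32 (not isolated)
Conditions: LDA, THF, −78 °C; CH2=NMe2+ I−, −78 °C → rt; MeI, MeOH/CH2Cl2, rt; aq NaHCO3
Reagents that add atoms: N,N-dimethylmethyleneiminium iodide (Eschenmoser's salt), C=[N+](C)C.[I-]
Why: Mannich reaction of the lactone enolate followed by quaternisation and Hofmann-type elimination installs the C15=C17 methylene; the C15 stereocentre of 31 is lost again and the oxirane tolerates LDA at −78 °C.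

Step 21
Reactants: 33 13-O-PMB α-methylene macrolide
Product: 34 (1S,2S,3E,7E,11S,12S,13S)-11,12-epoxy-13-hydroxycembra-3,7,15(17)-trien-16,2-olide
Conditions: DDQ, CH2Cl2/pH 7 phosphate buffer, 0 °C → rt
Reagents that add atoms: none
Why: Oxidative PMB cleavage with DDQ is neutral, so no C13 alkoxide is formed that could trigger Payne rearrangement of the adjacent oxirane or conjugate addition to the methylene lactone.

Step 22
Reactants: 34 C13 alcohol
Product: 35 (1S,2S,3E,7E,11S,12R,13S)-13-acetoxy-11,12-epoxycembra-3,7,15(17)-trien-16,2-olide (target)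
Conditions: Ac2O, pyridine, DMAP (cat.), CH2Cl2, 0 °C → rt
Reagents that add atoms: acetic anhydride, CC(=O)OC(C)=O
Why: DMAP-catalysed acetylation of the secondary alcohol does not affect the oxirane or the Michael acceptor.

**Compound list**

1 | ethyl acetoacetate | CCOC(=O)CC(C)=O | starting material
2 | 1-bromobut-2-yne | CC#CCBr | starting material
3 | ethyl 3-oxooct-6-ynoate | CCOC(=O)CC(=O)CCC#CC | intermediate
4 | ethyl (2Z)-3-[(diethoxyphosphoryl)oxy]oct-2-en-6-ynoate | CCOC(=O)/C=C(\OP(=O)(OCC)OCC)CCC#CC | intermediate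
5 | ethyl (2E)-3-methyloct-2-en-6-ynoate | CCOC(=O)/C=C(\C)CCC#CC | intermediate
6 | (2E)-3-methyloct-2-en-6-yn-1-ol | OC/C=C(\C)CCC#CC | intermediate
7 | (2E,6E)-3-methylocta-2,6-dien-1-ol carrying Cp2ZrCl on C7 (syn to H-6) and on oxygen (formed in situ) | C/C(=C\CC/C(C)=C/CO[Zr](Cl)(C1C=CC=C1)C1C=CC=C1)[Zr](Cl)(C1C=CC=C1)C1C=CC=C1 | intermediate
8 | (2E,6E)-7-iodo-3-methylocta-2,6-dien-1-ol | OC/C=C(\C)CC/C=C(\C)I | intermediate
9 | (2E,6E)-7-iodo-3-methylocta-2,6-dienal | O=C/C=C(\C)CC/C=C(\C)I | intermediate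
10 | 3-methylbut-2-en-1-ol (prenol) | CC(C)=CCO | starting material
11 | tert-butyldimethyl[(3-methylbut-2-en-1-yl)oxy]silane | CC(C)=CCO[Si](C)(C)C(C)(C)C | intermediate
12 | (2E)-4-[(tert-butyldimethylsilyl)oxy]-2-methylbut-2-en-1-ol (formed in situ) | OC/C(C)=C/CO[Si](C)(C)C(C)(C)C | intermediate
13 | (2E)-4-[(tert-butyldimethylsilyl)oxy]-2-methylbut-2-enal | O=C/C(C)=C/CO[Si](C)(C)C(C)(C)C | intermediate
14 | O-bis(isopinocampheyl)boryl derivative of 15 (formed in situ) | C=CC[C@H](OB([C@H]1[C@H](C)[C@H]2C[C@@H](C1)C2(C)C)[C@H]1[C@H](C)[C@H]2C[C@@H](C1)C2(C)C)/C(C)=C/CO[Si](C)(C)C(C)(C)C | intermediate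
15 | (4S,5E)-7-[(tert-butyldimethylsilyl)oxy]-5-methylhepta-1,5-dien-4-ol | C=CC[C@H](O)/C(C)=C/CO[Si](C)(C)C(C)(C)C | intermediate
16 | tert-butyl({(2E,4S)-4-[(4-methoxybenzyl)oxy]-3-methylhepta-2,6-dien-1-yl}oxy)dimethylsilane | C=CC[C@H](OCc1ccc(OC)cc1)/C(C)=C/CO[Si](C)(C)C(C)(C)C | intermediate
17 | 2-allyl-4,4,5,5-tetramethyl-1,3,2-dioxaborolane (allyl-Bpin) | C=CCB1OC(C)(C)C(C)(C)O1 | starting material
18 | tert-butyl({(2E,4S,6Z)-4-[(4-methoxybenzyl)oxy]-3-methyl-8-(4,4,5,5-tetramethyl-1,3,2-dioxaborolan-2-yl)octa-2,6-dien-1-yl}oxy)dimethylsilane | CC1(C)OB(C/C=C\C[C@H](OCc2ccc(OC)cc2)/C(C)=C/CO[Si](C)(C)C(C)(C)C)OC1(C)C | intermediate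
19 | C2–O–Bpin borate ester of 20 (formed in situ) | C=C[C@H](C[C@H](OCc1ccc(OC)cc1)/C(C)=C/CO[Si](C)(C)C(C)(C)C)[C@@H](OB1OC(C)(C)C(C)(C)O1)/C=C(\C)CC/C=C(\C)I | intermediate
20 | (2E,4S,6S,7R,8E,12E)-1-[(tert-butyldimethylsilyl)oxy]-6-ethenyl-13-iodo-4-[(4-methoxybenzyl)oxy]-3,9-dimethyltetradeca-2,8,12-trien-7-ol (cembrane labels 1S,2R,13S) | C=C[C@H](C[C@H](OCc1ccc(OC)cc1)/C(C)=C/CO[Si](C)(C)C(C)(C)C)[C@@H](O)/C=C(\C)CC/C=C(\C)I | intermediate
21 | B-alkyl-9-BBN adduct of 20, boron on C16 (formed in situ) | B1(CC[C@H](C[C@H](OCc3ccc(OC)cc3)/C(C)=C/CO[Si](C)(C)C(C)(C)C)[C@@H](O)/C=C(\C)CC/C=C(\C)I)C2CCCC1CCC2 | intermediate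
22 | C2,C16-diol: 20 with the ethenyl group converted to 2-hydroxyethyl (1R,2R,13S) | OCC[C@H](C[C@H](OCc1ccc(OC)cc1)/C(C)=C/CO[Si](C)(C)C(C)(C)C)[C@@H](O)/C=C(\C)CC/C=C(\C)I | intermediate
23 | lactol of 24 (C16 hemiacetal, anomer mixture, formed in situ) | OC1C[C@H](C[C@H](OCc2ccc(OC)cc2)/C(C)=C/CO[Si](C)(C)C(C)(C)C)[C@H](/C=C(\C)CC/C=C(\C)I)O1 | intermediate
24 | (4S,5R)-4-{(2S,3E)-5-[(tert-butyldimethylsilyl)oxy]-2-[(4-methoxybenzyl)oxy]-3-methylpent-3-en-1-yl}-5-[(1E,5E)-6-iodo-2-methylhepta-1,5-dien-1-yl]dihydrofuran-2(3H)-one | O=C1C[C@H](C[C@H](OCc2ccc(OC)cc2)/C(C)=C/CO[Si](C)(C)C(C)(C)C)[C@H](/C=C(\C)CC/C=C(\C)I)O1 | intermediate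
25 | (4S,5R)-4-{(2S,3E)-5-hydroxy-2-[(4-methoxybenzyl)oxy]-3-methylpent-3-en-1-yl}-5-[(1E,5E)-6-iodo-2-methylhepta-1,5-dien-1-yl]dihydrofuran-2(3H)-one | O=C1C[C@H](C[C@H](OCc2ccc(OC)cc2)/C(C)=C/CO)[C@H](/C=C(\C)CC/C=C(\C)I)O1 | intermediate
26 | (4S,5R)-4-{(2S)-2-[(2S,3S)-3-(hydroxymethyl)-2-methyloxiran-2-yl]-2-[(4-methoxybenzyl)oxy]ethyl}-5-[(1E,5E)-6-iodo-2-methylhepta-1,5-dien-1-yl]dihydrofuran-2(3H)-one | O=C1C[C@H](C[C@H](OCc2ccc(OC)cc2)[C@]3(C)O[C@H]3CO)[C@H](/C=C(\C)CC/C=C(\C)I)O1 | intermediate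
27 | (4S,5R)-4-{(2S)-2-[(2S,3R)-3-formyl-2-methyloxiran-2-yl]-2-[(4-methoxybenzyl)oxy]ethyl}-5-[(1E,5E)-6-iodo-2-methylhepta-1,5-dien-1-yl]dihydrofuran-2(3H)-one | O=C1C[C@H](C[C@H](OCc2ccc(OC)cc2)[C@]3(C)O[C@H]3C=O)[C@H](/C=C(\C)CC/C=C(\C)I)O1 | intermediate
28 | (4S,5R)-4-{(2S)-2-[(2S,3S)-3-ethenyl-2-methyloxiran-2-yl]-2-[(4-methoxybenzyl)oxy]ethyl}-5-[(1E,5E)-6-iodo-2-methylhepta-1,5-dien-1-yl]dihydrofuran-2(3H)-one | O=C1C[C@H](C[C@H](OCc2ccc(OC)cc2)[C@]3(C)O[C@H]3C=C)[C@H](/C=C(\C)CC/C=C(\C)I)O1 | intermediate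
29 | B-alkyl-9-BBN adduct of 28, boron on C9 (formed in situ) | O=C1C[C@H](C[C@H](OCc2ccc(OC)cc2)[C@]3(C)O[C@H]3CCB3C4CCCC3CCC4)[C@H](/C=C(\C)CC/C=C(\C)I)O1 | intermediate
30 | (1S,2R,3E,7E,11S,12R,13S)-11,12-epoxy-13-[(4-methoxybenzyl)oxy]-17-norcembra-3,7-dien-16,2-olide | C1C(=O)O[C@H]2/C=C(\C)CC/C=C(\C)CC[C@@H]3O[C@@]3(C)[C@@H](OCc3ccc(OC)cc3)C[C@@H]12 | intermediate
31 | 15-(dimethylaminomethyl) derivative of 30 (C15 epimers, formed in situ) | CN(C)CC1C(=O)O[C@H]2/C=C(\C)CC/C=C(\C)CC[C@@H]3O[C@@]3(C)[C@@H](OCc3ccc(OC)cc3)C[C@@H]12 | intermediate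
32 | trimethylammonium iodide (methiodide) of 31 (formed in situ) | C[N+](C)(C)CC1C(=O)O[C@H]2/C=C(\C)CC/C=C(\C)CC[C@@H]3O[C@@]3(C)[C@@H](OCc3ccc(OC)cc3)C[C@@H]12.[I-] | intermediate
33 | (1S,2S,3E,7E,11S,12R,13S)-11,12-epoxy-13-[(4-methoxybenzyl)oxy]cembra-3,7,15(17)-trien-16,2-olide | C=C1C(=O)O[C@H]2/C=C(\C)CC/C=C(\C)CC[C@@H]3O[C@@]3(C)[C@@H](OCc3ccc(OC)cc3)C[C@@H]12 | intermediate
34 | (1S,2S,3E,7E,11S,12S,13S)-11,12-epoxy-13-hydroxycembra-3,7,15(17)-trien-16,2-olide | C=C1C(=O)O[C@H]2/C=C(\C)CC/C=C(\C)CC[C@@H]3O[C@@]3(C)[C@@H](O)C[C@@H]12 | intermediate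
35 | (1S,2S,3E,7E,11S,12R,13S)-13-acetoxy-11,12-epoxycembra-3,7,15(17)-trien-16,2-olide | C=C1C(=O)O[C@H]2/C=C(\C)CC/C=C(\C)CC[C@@H]3O[C@@]3(C)[C@@H](OC(C)=O)C[C@@H]12 | target

**Step count and risks**

Total: 22 steps. Longest linear sequence: 17 steps (steps 1–6 and 12–22); the C10–C16 branch (steps 7–11) is 5 steps.

Steps most likely to fail:

1. Step 19. What may go wrong: hydride delivery to the allylic oxirane carbon (reductive opening) instead of clean hydroboration, loss of the C9 borate by 1,3-elimination onto the oxirane or by protodeboronation under base, and oligomerisation outrunning ring closure. Fallback: the oxirane would be introduced after the same C8–C9 ring closure. It sets out from 25. MnO2 oxidation should give the lactone 2-methyl-enal F1, and Wittig methylenation the lactone 9,11-diene F2. 9-BBN should add to the terminal C9=C10 bond of the diene to give the homoallylic B-alkyl-9-BBN adduct F3 (not isolated), and the Pd/Cs2CO3 conditions of step 19 should close the ring to the macrocyclic 3,7,11-triene F4. Methylenation as in step 20, through the Mannich base F5 and its methiodide F6 (both not isolated), should give the α-methylene triene F7. DDQ should then free the C13 allylic alcohol F8. Hydroxyl-directed VO(acac)2/t-BuOOH epoxidation of the C11=C12 bond (A(1,2)-strain control, oxygen delivered syn to the C13 hydroxyl with H-13 eclipsing the C12 methyl) should give the target's oxirane configuration, and the route is rejoined at 34.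

2. Step 12. What may go wrong: insufficient facial discrimination of the β,β-disubstituted enal by the catalyst, and leakage of E-boronate (incomplete Z-control in step 11) into the anti series that leads to the trans-lactone. Fallback: stoichiometric reagent control through an allene. It sets out from 13. Propargylation with allenylboronic acid pinacol ester under (S)-TRIP catalysis should give the (S)-homopropargylic alcohol F9, NaH/PMBCl its PMB ether F10, and Crabbé homologation (paraformaldehyde, CuBr, i-Pr2NH, dioxane, reflux) the terminal allene F11. Kinetic hydroboration of the terminal allene C=C with enantiopure 10-trimethylsilyl-9-borabicyclo[3.3.2]decane (the antipode that directs attack to the Re face of 9), followed by addition of 9 at −78 °C in the same flask and oxidative work-up, should give the syn adduct. The route is rejoined at 20, bypassing step 11 as well.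

3. Step 14. What may go wrong: oxidation of the allylic secondary C2 alcohol to the enone before the primary alcohol has been converted to the lactol. Fallback: the C2 hydroxyl is masked and C16 is taken to the acid. It sets out from 20. TESOTf/2,6-lutidine should give the C2 triethylsilyl ether F12, 9-BBN then NaOH/H2O2 the primary C16 alcohol F13, and TEMPO/PhI(OAc)2 in MeCN–water the C16 carboxylic acid F14. HF·pyridine should then remove both silyl groups, the γ-hydroxy acid should lactonise, and the route is rejoined at 25 (steps 14 and 15 replaced).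

Further compounds
F1 | step 19 | lactone enal: 25 with C10 oxidised to the aldehyde ((E)-2-methyl-enal) | O=C1C[C@H](C[C@H](OCc2ccc(OC)cc2)/C(C)=C/C=O)[C@H](/C=C(\C)CC/C=C(\C)I)O1
F2 | step 19 | lactone 9,11-diene (C9=C10–C11=C12, 11E), 13-O-PMB, 8-iodo | O=C1C[C@H](C[C@H](OCc2ccc(OC)cc2)/C(C)=C/C=C)[C@H](/C=C(\C)CC/C=C(\C)I)O1
F3 | step 19 | B-alkyl-9-BBN adduct of F2, boron on C9 (formed in situ) | O=C1C[C@H](C[C@H](OCc2ccc(OC)cc2)/C(C)=C/CCB2C3CCCC2CCC3)[C@H](/C=C(\C)CC/C=C(\C)I)O1
F4 | step 19 | (3E,7E,11E)-13-[(4-methoxybenzyl)oxy]-17-norcembra-3,7,11-trien-16,2-olide, cis-lactone, configured at C1, C2, C13 as in 30 | C1C(=O)O[C@H]2/C=C(\C)CC/C=C(\C)CC/C=C(\C)[C@@H](OCc3ccc(OC)cc3)C[C@@H]12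
F5 | step 19 | 15-(dimethylaminomethyl) derivative of F4 (formed in situ) | CN(C)CC1C(=O)O[C@H]2/C=C(\C)CC/C=C(\C)CC/C=C(\C)[C@@H](OCc3ccc(OC)cc3)C[C@@H]12
F6 | step 19 | methiodide of F5 (formed in situ) | C[N+](C)(C)CC1C(=O)O[C@H]2/C=C(\C)CC/C=C(\C)CC/C=C(\C)[C@@H](OCc3ccc(OC)cc3)C[C@@H]12.[I-]
F7 | step 19 | (3E,7E,11E)-13-[(4-methoxybenzyl)oxy]cembra-3,7,11,15(17)-tetraen-16,2-olide | C=C1C(=O)O[C@H]2/C=C(\C)CC/C=C(\C)CC/C=C(\C)[C@@H](OCc3ccc(OC)cc3)C[C@@H]12
F8 | step 19 | (3E,7E,11E)-13-hydroxycembra-3,7,11,15(17)-tetraen-16,2-olide | C=C1C(=O)O[C@H]2/C=C(\C)CC/C=C(\C)CC/C=C(\C)[C@@H](O)C[C@@H]12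
F9 | step 12 | (4S,5E)-7-[(tert-butyldimethylsilyl)oxy]-5-methylhept-5-en-1-yn-4-ol | C#CC[C@H](O)/C(C)=C/CO[Si](C)(C)C(C)(C)C
F10 | step 12 | 4-methoxybenzyl ether of F9 | C#CC[C@H](OCc1ccc(OC)cc1)/C(C)=C/CO[Si](C)(C)C(C)(C)C
F11 | step 12 | tert-butyl({(2E,4S)-4-[(4-methoxybenzyl)oxy]-3-methylocta-2,6,7-trien-1-yl}oxy)dimethylsilane (terminal allene) | C=C=CC[C@H](OCc1ccc(OC)cc1)/C(C)=C/CO[Si](C)(C)C(C)(C)C
F12 | step 14 | C2 triethylsilyl ether of 20 | C=C[C@H](C[C@H](OCc1ccc(OC)cc1)/C(C)=C/CO[Si](C)(C)C(C)(C)C)[C@@H](O[Si](CC)(CC)CC)/C=C(\C)CC/C=C(\C)I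
F13 | step 14 | primary C16 alcohol from F12 (ethenyl converted to 2-hydroxyethyl) | OCC[C@H](C[C@H](OCc1ccc(OC)cc1)/C(C)=C/CO[Si](C)(C)C(C)(C)C)[C@@H](O[Si](CC)(CC)CC)/C=C(\C)CC/C=C(\C)I
F14 | step 14 | C16 carboxylic acid from F13 | OC(=O)C[C@H](C[C@H](OCc1ccc(OC)cc1)/C(C)=C/CO[Si](C)(C)C(C)(C)C)[C@@H](O[Si](CC)(CC)CC)/C=C(\C)CC/C=C(\C)I
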